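**Retrosynthetic overview**

- The ester at O3 is made last from the eudesmane triol and (2S,3R)-2,3-epoxy-2-methylbutanoic acid; the acid comes from tiglic acid by Sharpless epoxidation of tiglyl alcohol.
- The triol comes from α-face dihydroxylation of C3=C4, after dehydrogenation of the C8 ketone to C6=C7 and after a formate hydrogenolysis that sets 5α-H and places the alkene at C3=C4.
- Key disconnection C9–C10: ring A carries oxygen at C3, a methyl on ortho C4 and a methyl on C10 para to C3, so it is a latent 2,4-dimethylphenol. The C5 side chain C6–C7–C8(OSi)=C9 closes ring B when C9 bonds to the para carbon C10 under anodic oxidation, and C7 relays its configuration to C10.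
- The cyclisation precursor comes from Evans deconjugative benzylation (sets C7), Mukaiyama hydration (C11–O) and a Weinreb ketone synthesis; the arene comes from 2,6-dimethylbenzoic acid.
- Ring order: aromatic ring A first, ring B in the key step, then reduction and oxygenation of ring A.

Key step: step 14

Remark: eudesmane numbering is used; the target is read as 3α-acyloxy, 4α-OH/4β-CH3, 5α-H, 10β-CH3 (3R,4S,5R,10R), and the acyl group as the (2S,3R)-epoxide of tiglic acid (oxirane methyls cis).

Remark: the enol ether of the cyclisation precursor is carried as the tert-butyldimethylsilyl ether, because it survives the unmasking of the phenol; C7 is only a relay centre and is flattened when C6=C7 is made.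

**Route**

Step 1
Reactants: 1 2,6-dimethylbenzoic acid
Product: 2 3-bromo-2,6-dimethylbenzoic acid
Conditions: NBS (1.0 equiv), conc. H2SO4, 0 °C → rt
Reagents that add atoms: N-bromosuccinimide, O=C1CCC(=O)N1Br
Why: Electrophilic aromatic bromination; C3 is ortho/para to the two methyl groups and meta to the carboxyl group, so all substituents direct to the same carbon and one equivalent should stop at the monobromide.

Step 2
Reactants: 2 3-bromo-2,6-dimethylbenzoic acid
Product: 3 3-hydroxy-2,6-dimethylbenzoic acid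
Conditions: Pd2(dba)3 (2 mol%), tBuXPhos (8 mol%), KOH (4 equiv), 1,4-dioxane/H2O, 100 °C; then aq. HCl
Reagents that add atoms: potassium hydroxide, [K+].[OH-]
Why: Palladium-catalysed hydroxylation of an aryl bromide (Buchwald C–O coupling with hydroxide), which tolerates the carboxylate and the ortho methyl group.

Step 3
Reactants: 3 3-hydroxy-2,6-dimethylbenzoic acid
Product: 4 3-(hydroxymethyl)-2,4-dimethylphenol
Conditions: BH3·SMe2 (3 equiv), THF, 0 °C → reflux; then MeOH
Reagents that add atoms: none
Why: Borane reduction of the hindered carboxylic acid through its acyloxyborane gives the benzylic alcohol, while the phenol is only held as a borate until the methanol quench.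

Step 4
Reactants: 4 3-(hydroxymethyl)-2,4-dimethylphenol
Product: 5 [3-(benzyloxy)-2,6-dimethylphenyl]methanol
Conditions: BnBr (1.05 equiv), K2CO3, acetone, reflux
Reagents that add atoms: benzyl bromide, BrCc1ccccc1
Why: Williamson etherification; carbonate deprotonates only the phenol, so the benzylic alcohol should stay free.

Step 5
Reactants: 5 [3-(benzyloxy)-2,6-dimethylphenyl]methanol
Product: 6 1-(benzyloxy)-3-(bromomethyl)-2,4-dimethylbenzene
Conditions: PBr3 (0.4 equiv), Et2O, 0 °C
Reagents that add atoms: phosphorus tribromide, BrP(Br)Br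
Why: Conversion of a benzylic alcohol into the bromide through its phosphite ester with bromide displacement; the aryl benzyl ether is inert.

Step 6
Reactants: 7 3-methylbut-2-enoic acid; 8 (R)-4-benzyl-1,3-oxazolidin-2-one
Product: 10 (R)-4-benzyl-3-(3-methylbut-2-enoyl)-1,3-oxazolidin-2-one, via mixed pivalic anhydride 9 (not isolated)
Conditions: PivCl, Et3N, THF, −20 °C; then LiCl, 8, −20 °C → rt
Reagents that add atoms: none
Why: N-Acylation of the oxazolidinone through the mixed pivalic anhydride (LiCl/Et3N protocol); the nucleophile attacks the less hindered senecioyl carbonyl.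

Step 7
Reactants: 10 (R)-4-benzyl-3-(3-methylbut-2-enoyl)-1,3-oxazolidin-2-one; 6 1-(benzyloxy)-3-(bromomethyl)-2,4-dimethylbenzene
Product: 12 (R)-4-benzyl-3-{(2R)-2-[3-(benzyloxy)-2,6-dimethylbenzyl]-3-methylbut-3-enoyl}-1,3-oxazolidin-2-one, via sodium dienolate 11 (not isolated)
Conditions: NaN(SiMe3)2 (1.1 equiv), THF, −78 °C; then 6, −78 → −40 °C
Reagents that add atoms: none
Why: Evans deconjugative α-alkylation; γ-deprotonation gives the chelated Z-dienolate, which is benzylated at the α-carbon on the face opposite the auxiliary benzyl group and so sets the (R) centre that becomes C7.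

Step 8
Reactants: 12 (R)-4-benzyl-3-{(2R)-2-[3-(benzyloxy)-2,6-dimethylbenzyl]-3-methylbut-3-enoyl}-1,3-oxazolidin-2-one
Product: 13 (R)-4-benzyl-3-{(2R)-2-[3-(benzyloxy)-2,6-dimethylbenzyl]-3-hydroxy-3-methylbutanoyl}-1,3-oxazolidin-2-one
Conditions: Co(acac)2 (20 mol%), PhSiH3 (2.5 equiv), O2 (1 atm), THF, rt
Reagents that add atoms: dioxygen, O=O
Why: Mukaiyama hydration (hydrogen-atom transfer from a cobalt hydride, capture of the tertiary radical by O2, reduction of the peroxide by the silane) gives the Markovnikov tertiary alcohol from the 1,1-disubstituted alkene without touching the neighbouring stereocentre.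

Step 9
Reactants: 13 (R)-4-benzyl-3-{(2R)-2-[3-(benzyloxy)-2,6-dimethylbenzyl]-3-hydroxy-3-methylbutanoyl}-1,3-oxazolidin-2-one
Product: 14 (2R)-2-[3-(benzyloxy)-2,6-dimethylbenzyl]-3-hydroxy-N-methoxy-N,3-dimethylbutanamide
Conditions: MeNH(OMe)·HCl (3 equiv), AlMe3 (3 equiv), CH2Cl2, −10 °C → rt
Reagents that add atoms: N,O-dimethylhydroxylamine hydrochloride, CNOC.Cl
Why: Weinreb transamination of the imide by the aluminium amide, directed to the exocyclic carbonyl by the β-aluminium alkoxide, should release the auxiliary without epimerisation.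

Step 10
Reactants: 14 (2R)-2-[3-(benzyloxy)-2,6-dimethylbenzyl]-3-hydroxy-N-methoxy-N,3-dimethylbutanamide
Product: 15 (2R)-2-[3-(benzyloxy)-2,6-dimethylbenzyl]-N-methoxy-N,3-dimethyl-3-(triethylsilyloxy)butanamide
Conditions: TESOTf, 2,6-lutidine, CH2Cl2, −78 → 0 °C
Reagents that add atoms: triethylsilyl trifluoromethanesulfonate, CC[Si](CC)(CC)OS(=O)(=O)C(F)(F)F
Why: Silyl triflate silylation of the hindered tertiary alcohol, which blocks retro-aldol cleavage of the later β-oxy ketone and keeps the hydroxyl from capturing the oxidised arene in the key step.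

Step 11
Reactants: 15 (2R)-2-[3-(benzyloxy)-2,6-dimethylbenzyl]-N-methoxy-N,3-dimethyl-3-(triethylsilyloxy)butanamide
Product: 16 (3R)-3-[3-(benzyloxy)-2,6-dimethylbenzyl]-4-methyl-4-(triethylsilyloxy)pentan-2-one
Conditions: MeMgBr (3 equiv), THF, 0 °C → rt; aq. NH4Cl at 0 °C
Reagents that add atoms: methylmagnesium bromide, C[Mg]Br
Why: Weinreb ketone synthesis; the chelated tetrahedral intermediate collapses only on work-up, so neither over-addition nor enolisation of the new ketone at C7 should occur.

Step 12
Reactants: 16 (3R)-3-[3-(benzyloxy)-2,6-dimethylbenzyl]-4-methyl-4-(triethylsilyloxy)pentan-2-one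
Product: 17 (3R)-3-(3-hydroxy-2,6-dimethylbenzyl)-4-methyl-4-(triethylsilyloxy)pentan-2-one
Conditions: H2 (1 atm), Pd/C (10% palladium on carbon), EtOAc, rt
Reagents that add atoms: none
Why: Hydrogenolysis of the aryl benzyl ether; the hindered ketone and the tertiary silyl ether are inert.

Step 13
Reactants: 17 (3R)-3-(3-hydroxy-2,6-dimethylbenzyl)-4-methyl-4-(triethylsilyloxy)pentan-2-one
Product: 21 3-{(2R)-3-(tert-butyldimethylsilyloxy)-2-[2-(triethylsilyloxy)propan-2-yl]but-3-en-1-yl}-2,4-dimethylphenol, via aryl trimethylsilyl ether 18 (not isolated), via lithium enolate 19 (not isolated), via bis-silyl compound 20 (not isolated)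
Conditions: TMSCl (1.05 equiv), Et3N, THF, 0 °C, filter and concentrate; LiN(iPr)2 (1.2 equiv), THF, −78 °C; TBSOTf, −78 °C; then K2CO3 (0.2 equiv), MeOH, 0 °C
Reagents that add atoms: tert-butyldimethylsilyl trifluoromethanesulfonate, CC(C)(C)[Si](C)(C)OS(=O)(=O)C(F)(F)F (chlorotrimethylsilane, C[Si](C)(C)Cl, adds atoms only to 18–20)
Why: Transient O-silylation of the phenol, kinetic deprotonation of the methyl ketone at CH3 and O-silylation give the terminal silyl enol ether, and brief carbonate methanolysis should remove only the far more labile aryl trimethylsilyl ether.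

Step 14
Reactants: 21 3-{(2R)-3-(tert-butyldimethylsilyloxy)-2-[2-(triethylsilyloxy)propan-2-yl]but-3-en-1-yl}-2,4-dimethylphenol
Product: 22 (7R,10S)-11-(triethylsilyloxy)eudesma-1,4-diene-3,8-dione
Conditions: undivided cell, reticulated vitreous carbon anode, Pt cathode, constant current (about 2.2 F/mol), LiClO4 (0.1 M), 2,6-lutidine (3 equiv), MeCN/(CF3)2CHOH 4:1, rt
Reagents that add atoms: none
Why: The lutidine-bound phenol is the most easily oxidised group and should lose two electrons and a proton at the anode to a phenoxonium ion that the fluoroalcohol stabilises but does not capture; C9 of the tethered silyl enol ether then adds to the para carbon C10, and the silyloxycarbenium ion hands its silyl group to the solvent, leaving the C8 ketone and the cross-conjugated dienone. The closest known reactions are anodic and PhI(OAc)2-mediated para-dearomatisations of 4-alkylphenols by tethered π-nucleophiles and anodic couplings of silyl enol ethers with electron-rich arenes. Ring B closes as a six-membered carbocycle (6-endo with respect to the enol ether, whose C8=C9 bond lies inside the new ring) through a chair-like transition state with the new C9–C10 bond perpendicular to the arene plane. C10 is the only new stereocentre and is controlled by C7: with the bulky CMe2OSiEt3 group equatorial in that chair, C9 reaches one arene face, so the C10 methyl becomes axial on ring B and cis to the C7 substituent. The step needs para (C10) over ortho (C4) attack, which the larger para coefficient of the phenoxonium ion and the greater stability of the 2,5-dienone favour, and carbon over solvent capture, which the non-nucleophilic medium secures. Any C10 epimer should be removed by chromatography here, because C7 is later flattened and a C10 error would then appear as the enantiomer.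

Step 15
Reactants: 22 (7R,10S)-11-(triethylsilyloxy)eudesma-1,4-diene-3,8-dione
Product: 23 (7R,10R)-11-(triethylsilyloxy)eudesm-4-ene-3,8-dione
Conditions: RhCl(PPh3)3 (5 mol%), H2 (1 atm), benzene/EtOH, rt
Reagents that add atoms: none
Why: Homogeneous hydrogenation with Wilkinson's catalyst should reduce only the unhindered disubstituted C1=C2 bond of the cross-conjugated dienone (as in santonin) and leave the tetrasubstituted C4=C5 bond and both ketones.

Step 16
Reactants: 23 (7R,10R)-11-(triethylsilyloxy)eudesm-4-ene-3,8-dione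
Product: 24 (3S,7R,10R)-3-hydroxy-11-(triethylsilyloxy)eudesm-4-en-8-one
Conditions: NaBH4 (1.0 equiv), CeCl3·7H2O (1.1 equiv), MeOH, −78 °C
Reagents that add atoms: none
Why: Luche 1,2-reduction; the cerium-activated enone carbonyl C3 should react before the hindered α-branched C8 ketone, and hydride enters on the α face anti to the C10 methyl, giving the 3β (3S) allylic alcohol.

Step 17
Reactants: 24 (3S,7R,10R)-3-hydroxy-11-(triethylsilyloxy)eudesm-4-en-8-one
Product: 25 (3S,7R,10R)-8-oxo-11-(triethylsilyloxy)eudesm-4-en-3-yl formate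
Conditions: acetic formic anhydride, pyridine, CH2Cl2, 0 °C
Reagents that add atoms: acetic formic anhydride, CC(=O)OC=O
Why: O-Formylation of the secondary allylic alcohol by the mixed anhydride (the formyl group is the more electrophilic acyl), with retention at C3.

Step 18
Reactants: 25 (3S,7R,10R)-8-oxo-11-(triethylsilyloxy)eudesm-4-en-3-yl formate
Product: 26 (5R,7R,10R)-11-(triethylsilyloxy)eudesm-3-en-8-one
Conditions: Pd(OAc)2 (10 mol%), nBu3P (10 mol%), THF, rt → 60 °C
Reagents that add atoms: none
Why: Tsuji–Mandai hydrogenolysis of an allylic formate; zerovalent palladium ionises the 3β-formate with inversion, decarboxylation leaves a π-allylpalladium hydride on the α face, and hydride is delivered on that face to the more substituted terminus C5, setting the 5α-H trans ring fusion and moving the alkene to C3=C4.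

Step 19
Reactants: 26 (5R,7R,10R)-11-(triethylsilyloxy)eudesm-3-en-8-one
Product: 27 (5R,10R)-11-(triethylsilyloxy)eudesma-3,6-dien-8-one
Conditions: IBX (3 equiv), 4-methoxypyridine N-oxide (3 equiv), DMSO, rt → 45 °C
Reagents that add atoms: none
Why: Nicolaou IBX dehydrogenation of a ketone through its enol; C10 is quaternary, so only the C7 enol is productive and C6=C7 is the only possible enone, and the relay centre C7 is erased.

Step 20
Reactants: 27 (5R,10R)-11-(triethylsilyloxy)eudesma-3,6-dien-8-one
Product: 28 (3R,4S,5R,10R)-3,4-dihydroxy-11-(triethylsilyloxy)eudesm-6-en-8-one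
Conditions: OsO4 (5 mol%), NMO (1.5 equiv), acetone/H2O, rt
Reagents that add atoms: N-methylmorpholine N-oxide, C[N+]1([O-])CCOCC1; water, O; both oxygens are delivered through OsO4, O=[Os](=O)(=O)=O
Why: Upjohn dihydroxylation; the electron-rich trisubstituted C3=C4 alkene should react far faster than the hindered electron-poor enone alkene, and the syn addition comes from the α face anti to the axial C10 methyl, giving the 3α,4α-diol (3R,4S).

Step 21
Reactants: 28 (3R,4S,5R,10R)-3,4-dihydroxy-11-(triethylsilyloxy)eudesm-6-en-8-one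
Product: 29 (3R,4S,5R,10R)-3,4,11-trihydroxyeudesm-6-en-8-one
Conditions: HF·pyridine, pyridine, THF, 0 °C → rt
Reagents that add atoms: none
Why: Fluoride cleavage of the tertiary triethylsilyl ether, done before the acid-sensitive epoxy ester is in place.

Step 22
Reactants: 30 tiglic acid
Product: 31 (E)-2-methylbut-2-en-1-ol
Conditions: LiAlH4, Et2O, 0 °C → rt
Reagents that add atoms: none
Why: 1,2-Reduction of the unsaturated acid by LiAlH4 with the alkene geometry retained.

Step 23
Reactants: 31 (E)-2-methylbut-2-en-1-ol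
Product: 32 [(2R,3R)-2,3-dimethyloxiran-2-yl]methanol
Conditions: Ti(OiPr)4 (10 mol%), D-(−)-diethyl tartrate (12 mol%), tBuOOH (2 equiv), 4 Å sieves, CH2Cl2, −20 °C
Reagents that add atoms: tert-butyl hydroperoxide, CC(C)(C)OO
Why: Sharpless asymmetric epoxidation; the titanium D-(−)-tartrate catalyst selects the alkene face that gives the (2R,3R)-epoxy alcohol, and the E alkene fixes the two methyl groups cis on the oxirane.

Step 24
Reactants: 32 [(2R,3R)-2,3-dimethyloxiran-2-yl]methanol
Product: 33 (2S,3R)-2,3-dimethyloxirane-2-carboxylic acid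
Conditions: RuCl3 (2 mol%), NaIO4 (3 equiv), CCl4/MeCN/H2O, rt
Reagents that add atoms: water, O (through the aldehyde hydrate); sodium periodate as terminal oxidant, [Na+].[O-]I(=O)(=O)=O
Why: Sharpless ruthenium tetroxide oxidation of a primary alcohol to the acid leaves the epoxide intact; the C2 descriptor changes from R to S only through the priority rules.

Step 25
Reactants: 33 (2S,3R)-2,3-dimethyloxirane-2-carboxylic acid; 29 (3R,4S,5R,10R)-3,4,11-trihydroxyeudesm-6-en-8-one
Product: 35 (3R,4S,5R,10R)-4,11-dihydroxy-8-oxoeudesm-6-en-3-yl (2S,3R)-2,3-dimethyloxirane-2-carboxylate, via mixed Yamaguchi anhydride 34 (not isolated)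
Conditions: 2,4,6-Cl3C6H2COCl, Et3N, THF, rt; then 29, DMAP, toluene, rt → 40 °C
Reagents that add atoms: none
Why: Yamaguchi esterification; DMAP attacks the less hindered epoxy-acyl carbonyl of the mixed anhydride, and only the secondary C3 hydroxyl should be acylated because the C4 and C11 hydroxyls are tertiary.

**Compound list**

1 | 2,6-dimethylbenzoic acid | Cc1cccc(C)c1C(=O)O | starting material
2 | 3-bromo-2,6-dimethylbenzoic acid | Cc1ccc(Br)c(C)c1C(=O)O | intermediate
3 | 3-hydroxy-2,6-dimethylbenzoic acid | Cc1ccc(O)c(C)c1C(=O)O | intermediate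
4 | 3-(hydroxymethyl)-2,4-dimethylphenol | Cc1ccc(O)c(C)c1CO | intermediate
5 | [3-(benzyloxy)-2,6-dimethylphenyl]methanol | Cc1ccc(OCc2ccccc2)c(C)c1CO | intermediate
6 | 1-(benzyloxy)-3-(bromomethyl)-2,4-dimethylbenzene | Cc1ccc(OCc2ccccc2)c(C)c1CBr | intermediate
7 | 3-methylbut-2-enoic acid | CC(C)=CC(=O)O | starting material
8 | (R)-4-benzyl-1,3-oxazolidin-2-one | O=C1N[C@H](Cc2ccccc2)CO1 | starting material
9 | 3-methylbut-2-enoic pivalic anhydride (not isolated) | CC(C)=CC(=O)OC(=O)C(C)(C)C | intermediate
10 | (R)-4-benzyl-3-(3-methylbut-2-enoyl)-1,3-oxazolidin-2-one | CC(C)=CC(=O)N1[C@H](Cc2ccccc2)COC1=O | intermediate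
11 | sodium (Z)-dienolate of 10 (not isolated) | [Na+].[O-]/C(=C\C(C)=C)N1[C@H](Cc2ccccc2)COC1=O | intermediate
12 | (R)-4-benzyl-3-{(2R)-2-[3-(benzyloxy)-2,6-dimethylbenzyl]-3-methylbut-3-enoyl}-1,3-oxazolidin-2-one | C=C(C)[C@@H](Cc1c(C)ccc(OCc2ccccc2)c1C)C(=O)N1[C@H](Cc2ccccc2)COC1=O | intermediate
13 | (R)-4-benzyl-3-{(2R)-2-[3-(benzyloxy)-2,6-dimethylbenzyl]-3-hydroxy-3-methylbutanoyl}-1,3-oxazolidin-2-one | CC(C)(O)[C@@H](Cc1c(C)ccc(OCc2ccccc2)c1C)C(=O)N1[C@H](Cc2ccccc2)COC1=O | intermediate
14 | (2R)-2-[3-(benzyloxy)-2,6-dimethylbenzyl]-3-hydroxy-N-methoxy-N,3-dimethylbutanamide | CON(C)C(=O)[C@H](Cc1c(C)ccc(OCc2ccccc2)c1C)C(C)(C)O | intermediate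
15 | (2R)-2-[3-(benzyloxy)-2,6-dimethylbenzyl]-N-methoxy-N,3-dimethyl-3-(triethylsilyloxy)butanamide | CON(C)C(=O)[C@H](Cc1c(C)ccc(OCc2ccccc2)c1C)C(C)(C)O[Si](CC)(CC)CC | intermediate
16 | (3R)-3-[3-(benzyloxy)-2,6-dimethylbenzyl]-4-methyl-4-(triethylsilyloxy)pentan-2-one | CC(=O)[C@H](Cc1c(C)ccc(OCc2ccccc2)c1C)C(C)(C)O[Si](CC)(CC)CC | intermediate
17 | (3R)-3-(3-hydroxy-2,6-dimethylbenzyl)-4-methyl-4-(triethylsilyloxy)pentan-2-one | CC(=O)[C@H](Cc1c(C)ccc(O)c1C)C(C)(C)O[Si](CC)(CC)CC | intermediate
18 | (3R)-3-[2,6-dimethyl-3-(trimethylsilyloxy)benzyl]-4-methyl-4-(triethylsilyloxy)pentan-2-one (not isolated) | CC(=O)[C@H](Cc1c(C)ccc(O[Si](C)(C)C)c1C)C(C)(C)O[Si](CC)(CC)CC | intermediate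
19 | terminal lithium enolate of 18 (not isolated) | [Li+].[O-]C(=C)[C@H](Cc1c(C)ccc(O[Si](C)(C)C)c1C)C(C)(C)O[Si](CC)(CC)CC | intermediate
20 | tert-butyldimethylsilyl enol ether of 18, aryl trimethylsilyl ether retained (not isolated) | C=C(O[Si](C)(C)C(C)(C)C)[C@H](Cc1c(C)ccc(O[Si](C)(C)C)c1C)C(C)(C)O[Si](CC)(CC)CC | intermediate
21 | 3-{(2R)-3-(tert-butyldimethylsilyloxy)-2-[2-(triethylsilyloxy)propan-2-yl]but-3-en-1-yl}-2,4-dimethylphenol | C=C(O[Si](C)(C)C(C)(C)C)[C@H](Cc1c(C)ccc(O)c1C)C(C)(C)O[Si](CC)(CC)CC | intermediate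
22 | (7R,10S)-11-(triethylsilyloxy)eudesma-1,4-diene-3,8-dione | O=C1C=C[C@]2(C)CC(=O)[C@@H](C(C)(C)O[Si](CC)(CC)CC)CC2=C1C | intermediate
23 | (7R,10R)-11-(triethylsilyloxy)eudesm-4-ene-3,8-dione | O=C1CC[C@]2(C)CC(=O)[C@@H](C(C)(C)O[Si](CC)(CC)CC)CC2=C1C | intermediate
24 | (3S,7R,10R)-3-hydroxy-11-(triethylsilyloxy)eudesm-4-en-8-one | O[C@H]1CC[C@]2(C)CC(=O)[C@@H](C(C)(C)O[Si](CC)(CC)CC)CC2=C1C | intermediate
25 | (3S,7R,10R)-8-oxo-11-(triethylsilyloxy)eudesm-4-en-3-yl formate | O=CO[C@H]1CC[C@]2(C)CC(=O)[C@@H](C(C)(C)O[Si](CC)(CC)CC)CC2=C1C | intermediate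
26 | (5R,7R,10R)-11-(triethylsilyloxy)eudesm-3-en-8-one | C1C[C@]2(C)CC(=O)[C@@H](C(C)(C)O[Si](CC)(CC)CC)C[C@H]2C(C)=C1 | intermediate
27 | (5R,10R)-11-(triethylsilyloxy)eudesma-3,6-dien-8-one | C1C[C@]2(C)CC(=O)C(C(C)(C)O[Si](CC)(CC)CC)=C[C@H]2C(C)=C1 | intermediate
28 | (3R,4S,5R,10R)-3,4-dihydroxy-11-(triethylsilyloxy)eudesm-6-en-8-one | O[C@@H]1CC[C@]2(C)CC(=O)C(C(C)(C)O[Si](CC)(CC)CC)=C[C@H]2[C@]1(C)O | intermediate
29 | (3R,4S,5R,10R)-3,4,11-trihydroxyeudesm-6-en-8-one | O[C@@H]1CC[C@]2(C)CC(=O)C(C(C)(C)O)=C[C@H]2[C@]1(C)O | intermediate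
30 | tiglic acid, (E)-2-methylbut-2-enoic acid | C/C=C(\C)C(=O)O | starting material
31 | (E)-2-methylbut-2-en-1-ol | C/C=C(\C)CO | intermediate
32 | [(2R,3R)-2,3-dimethyloxiran-2-yl]methanol | C[C@H]1O[C@]1(C)CO | intermediate
33 | (2S,3R)-2,3-dimethyloxirane-2-carboxylic acid | C[C@H]1O[C@]1(C)C(=O)O | intermediate
34 | (2S,3R)-2,3-dimethyloxirane-2-carboxylic 2,4,6-trichlorobenzoic anhydride (not isolated) | C[C@H]1O[C@]1(C)C(=O)OC(=O)c1c(Cl)cc(Cl)cc1Cl | intermediate
35 | (3R,4S,5R,10R)-4,11-dihydroxy-8-oxoeudesm-6-en-3-yl (2S,3R)-2,3-dimethyloxirane-2-carboxylate (CNP0272928.1) | C[C@H]1O[C@]1(C)C(=O)O[C@@H]1CC[C@]2(C)CC(=O)C(C(C)(C)O)=C[C@H]2[C@]1(C)O | target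

**Step count and risks**

Total step count: 25. Longest linear sequence: 21 steps (steps 1–5, 7–21 and 25).

Steps most likely to fail:

1. Step 14 (anodic ring closure). The electrolysis may lose material through over-oxidation of the dienone or through intermolecular coupling of the oxidised phenol before C9 reaches C10; facial selectivity at C10 may also be low. Fallback without an oxidant: set out from 17 and run step 13 as far as bis-silyl compound 20. Brominate its silyl enol ether with N-bromosuccinimide in THF at −78 °C and free the phenol with citric acid in methanol, which should give (3R)-1-bromo-3-(3-hydroxy-2,6-dimethylbenzyl)-4-methyl-4-(triethylsilyloxy)pentan-2-one F1. KOtBu (1.0 equiv) in tBuOH/THF at 0 °C should then alkylate the phenolate at its para carbon with the bromomethyl ketone (Winstein–Masamune dearomatising alkylation, Ar1-6 participation) and return to 22.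

2. Step 19 (dehydrogenation to C6=C7). Enolisation toward the hindered C7 may be too slow for turnover, or the C11 silyloxy group may be lost by β-elimination from the enol. Fallback that separates enolisation from oxidation: from 26, TMSCl/NaI/Et3N in MeCN at rt (equilibrating conditions) should give the C7=C8 enol ether (5R,10R)-8-(trimethylsilyloxy)-11-(triethylsilyloxy)eudesma-3,7-diene F2. Pd(OAc)2 (1.1 equiv) in MeCN at rt (Saegusa–Ito oxidation; the only β-hydrogens are on C6) returns to 27.

3. Step 18 (formate hydrogenolysis). Ionisation next to the tetrasubstituted C4=C5 alkene may be slow, hydride may be delivered to C3 instead of C5, or the π-allyl complex may collapse to a diene. Fallback by dissolving-metal reduction: from 23, Li (6 equiv) in NH3/THF with tBuOH (2 equiv) at −78 °C should reduce the enone to the C3–C4 lithium enolate with axial protonation at C5 (5α-H), and the C8 ketone to the equatorial alkoxide. Isoprene quench, removal of NH3 and PhNTf2 in THF should give (5R,7S,8S,10R)-8-hydroxy-11-(triethylsilyloxy)eudesm-3-en-3-yl trifluoromethanesulfonate F3. Pd(OAc)2/PPh3, Bu3N and HCO2H in DMF at 60 °C reduce the enol triflate to (5R,7S,8S,10R)-11-(triethylsilyloxy)eudesm-3-en-8-ol F4, and Dess–Martin periodinane in CH2Cl2 returns to 26.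

Further compounds
F1 | step 14 | (3R)-1-bromo-3-(3-hydroxy-2,6-dimethylbenzyl)-4-methyl-4-(triethylsilyloxy)pentan-2-one | BrCC(=O)[C@H](Cc1c(C)ccc(O)c1C)C(C)(C)O[Si](CC)(CC)CC
F2 | step 19 | (5R,10R)-8-(trimethylsilyloxy)-11-(triethylsilyloxy)eudesma-3,7-diene | C1C[C@]2(C)CC(O[Si](C)(C)C)=C(C(C)(C)O[Si](CC)(CC)CC)C[C@H]2C(C)=C1
F3 | step 18 | (5R,7S,8S,10R)-8-hydroxy-11-(triethylsilyloxy)eudesm-3-en-3-yl trifluoromethanesulfonate | C1C[C@]2(C)C[C@H](O)[C@@H](C(C)(C)O[Si](CC)(CC)CC)C[C@H]2C(C)=C1OS(=O)(=O)C(F)(F)F
F4 | step 18 | (5R,7S,8S,10R)-11-(triethylsilyloxy)eudesm-3-en-8-ol | C1C[C@]2(C)C[C@H](O)[C@@H](C(C)(C)O[Si](CC)(CC)CC)C[C@H]2C(C)=C1
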